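Count the hot minutes. I have to say which flask holds the most target at the end.

| flask | starting material | partner | reagent | temperature | remark | time |
|---|---|---|---|---|---|---|
| red | 0.10 M | 0.12 M | 0.15 M | 35 °C | run made earlier |  |
| violet | 0.10 M | 0.12 M | 0.075 M | 50 °C | run made earlier |  |
| amber | 0.10 M | 0.12 M | 0.30 M | 35 °C | run made earlier |  |
| west | 0.10 M | 0.120 M | 0.150 M |  | everything together at the start at 30 °C, warmed to 50 °C at 50 min | 1.0 h |
| east | 0.10 M | 0.120 M | 0.150 M | 50 °C | everything together at the start | 1.0 h |
| south | 0.10 M (fed, over 50 min) | 0.120 M | 0.150 M | 50 °C | all else is in the flask from the start; the feed brings no volume worth counting | 1.0 h |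
| north-west | 0.10 M | 0.120 M (fed, over 50 min) | 0.150 M |  | the addition at 30 °C, then warmed to 50 °C; the feed brings no volume worth counting | 1.0 h |

red run (percent of the starting material charged)

| time / min | target / % | starting material / % |
|---|---|---|
| 20.0 | 1 | 105 |
| 40.0 | 2 | 98 |
| 60.0 | 0 | 92 |
| 80.0 | 2 | 94 |
| 120 | 3 | 91 |

violet run (percent of the starting material charged)

| time / min | target / % | starting material / % |
|---|---|---|
| 5.00 | 0 | 98 |
| 15.0 | 0 | 101 |
| 25.0 | 0 | 96 |
| 40.0 | 2 | 97 |
| 60.0 | 7 | 97 |
| 80.0 | 7 | 92 |

amber run (percent of the starting material charged)

| time / h | target / % | starting material / % |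
|---|---|---|
| 0.417 | 1 | 99 |
| 0.833 | 0 | 94 |
| 1.33 | 5 | 90 |
| 2.00 | 12 | 80 |
| 3.00 | 19 | 75 |

(standard deviation of a reading: 2 percentage points)

- the flask with the highest amount of target, in percent of the starting material charged ("all alike" if they lie within 1.5 percentage points) (west / east / south / north-west / all alike)
- final target, as a percentage of the starting material charged, in west
- final target, as a percentage of the starting material charged, in east
- final target, as a percentage of the starting material charged, in south
- final target, as a percentage of the starting material charged, in north-west

- what was read earlier has a scatter of 2 percentage points, one standard deviation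
- a reading or a percentage of target counts all its forms, free or not

Amber and violet can be read at both ends. Early on, starting material falls before target appears: amber shows 94% starting material and 0% target at 0.833 h. Later, target follows the loss: violet holds 7% target against 8.00% lost at 80.0 min. Joining the ends gives a straight line that starts after a lag, which violet reads as 10.0 min, with the full scatter of its readings.

Amber, with twice the reagent of red, loses starting material about twice as fast, so I scale the loss with reagent. Violet, scaled to 0.150 M of reagent, gives 0.120 h⁻¹. I call this the hot pace, the share of the starting material charged that is lost per hour at 50 °C with 0.150 M of reagent; it is a pseudo-first-order rate, read from the readings.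

Target ≈ hot pace × (hot time − lag)

Temperature comes first. Amber, scaled the same way, gives 0.0417 h⁻¹ at 35 °C, slower than the hot pace. East is hot from the start:

east: 10.0%

In south, feeding starting material over 50 min takes half of that time off the mean stay of a portion:

south: 5.00%

In west, warming late leaves the hot time after 50 min, and I take the lag as spent in the cold:

west: 2.00%

Red, violet and amber hold partner at 0.12 M, so they say nothing about feeding it, and I put north-west at west's figure. My choice is east.

The forecast also says east, with 9.5% in east, 4% in south, 2.2% in west and 1.8% in north-west, a little under mine in east and south, and it holds that “the cool period does little”.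

East ends highest at 8.63%, with south at 4.53%, west at 1.67% and north-west at 1.28%.

    starting material + reagent → open intermediate (k = 1.40 M⁻¹ h⁻¹, Ea = 62.0 kJ mol⁻¹)
    reagent + partner → second intermediate (k = 11.0 M⁻¹ h⁻¹, Ea = 65.0 kJ mol⁻¹)
    open intermediate + second intermediate → target (k = 70.0 M⁻¹ h⁻¹, Ea = 68.0 kJ mol⁻¹)
    2 open intermediate → homo product (k = 120 M⁻¹ h⁻¹, Ea = 58.0 kJ mol⁻¹)
    reagent → decomposition product (k = 2.60 × 10⁻⁴ h⁻¹, Ea = 124 kJ mol⁻¹)
    crystals ⇌ target, rate k6*(cs6 - [target]) while solid is left; crystals form when [target] > cs6 (solubility = 2.20 mM, k = 3.40 h⁻¹)
    (constants at 50 °C)

At the start of east, reagent is used 9.4 times as fast in forming second intermediate as in forming open intermediate. East leads south by 4.1 percentage points, and the answer for east has moved by 5 points at 0.0759 M of reagent, the time held, or at 0.517 h, the amounts held. At 0.517 h in east the hot pace gives 4.20%, less than south's final figure.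

The neighbour, east with 0.48 M of partner, gets the same 10.0% from the hot pace, which has no partner term. The neighbour gives 4.20%, with 96% of its starting material and 1.6% of its reagent left, and reagent is the first charge to run out there, the limiting reagent.

The runs stem from a simulated flask with made-up constants, and the scatter is random.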